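## Retrosynthetic overview

1. The C40 chain is cut at C11=C12 and C11'=C12' (two Horner–Wadsworth–Emmons olefinations) into a C15 aldehyde of ring A (the 3,6-dihydroxy ring, unprimed carotenoid locants), a C10 bis-phosphonate and a C15 aldehyde of ring B (the acetylenic ring, primed locants). Two benzoates are removed last.
2. Ring B aldehyde: C8'–C9' by Sonogashira coupling, and C3'–OH by asymmetric hydroboration of the C2'=C3' olefin of a 1-alkynyl-2,6,6-trimethylcyclohexa-1,4-diene.
3. Key disconnection: that diene is opened across C2'=C3' and C5'=C6' by a [3+3] double Wittig annulation into butane-1,3-diylbis(triphenylphosphonium) dibromide and OHC–CMe2–CO–C≡C–Si(iPr)3. Enabling feature: in ring B, C2' and C6' both sit on the quaternary C1', which gives a non-enolisable 1,3-dicarbonyl partner and blocks aromatisation of the skipped diene. C3' and C5' flank the single methylene C4', which gives a 1,3-bis-ylide partner.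
4. Ring A: (R)-4-hydroxy enone from ketoisophorone by asymmetric transfer hydrogenation; 1,4-relay from C3 to C6 in the acetylide addition; 7E-olefin by hydroalumination; Mitsunobu inversion at C3 to reach the 3,6-cis-diol.
5. Ring order: ring B is the only ring that is built (step 5); ring A is bought as ketoisophorone.

Key step: step 5

Remark (assumptions): compounds 1, 3, 6, 12, 18, 20 and 25 are taken as commercial. The transfer hydrogenation in step 11 is assumed to follow the usual sense for aryl and alkenyl ketones, (R,R)-ligand giving the (R)-carbinol; the mirror-image ligand would be used otherwise.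

## Route

Step 1
Reactants: 1 methyl 3-hydroxy-2,2-dimethylpropanoate
Product: 2 3-hydroxy-N-methoxy-N,2,2-trimethylpropanamide
Conditions: MeNH(OMe)·HCl (1.5 equiv), iPrMgCl (4.5 equiv), THF, −20 → 0 °C
Reagents that add atoms: N,O-dimethylhydroxylamine hydrochloride, CNOC.Cl
Why: Aminolysis of the ester by the magnesium amide (Weinreb amide formation) should tolerate the hydroxyl as its magnesium alkoxide; no stereocentre is involved.

Step 2
Reactants: 2 3-hydroxy-N-methoxy-N,2,2-trimethylpropanamide; 3 ethynyltriisopropylsilane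
Product: 4 1-hydroxy-2,2-dimethyl-5-(triisopropylsilyl)pent-4-yn-3-one
Conditions: 3 (2.5 equiv), n-BuLi (2.4 equiv), THF, −78 °C; then 2, −78 → 0 °C; 1 M HCl quench
Reagents that add atoms: none
Why: Weinreb ketone synthesis: the lithium acetylide should add only once because the chelated tetrahedral intermediate persists until the acidic quench, and the quaternary α-carbon rules out enolisation; no stereocentre is formed.

Step 3
Reactants: 4 1-hydroxy-2,2-dimethyl-5-(triisopropylsilyl)pent-4-yn-3-one
Product: 5 2,2-dimethyl-3-oxo-5-(triisopropylsilyl)pent-4-ynal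
Conditions: DMP (1,1,1-triacetoxy-1,1-dihydro-1,2-benziodoxol-3(1H)-one, 1.2 equiv), CH2Cl2, 0 °C → rt
Reagents that add atoms: none
Why: Periodinane oxidation of the neopentyl primary alcohol under neutral conditions should leave the non-enolisable β-keto aldehyde and the silyl alkyne intact; no stereocentre is formed.

Step 4
Reactants: 6 1,3-dibromobutane (racemic)
Product: 7 butane-1,3-diylbis(triphenylphosphonium) dibromide (racemic)
Conditions: PPh3 (2.4 equiv), DMF, 150 °C, sealed tube; trituration with Et2O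
Reagents that add atoms: triphenylphosphine, c1ccc(cc1)P(c1ccccc1)c1ccccc1
Why: Double SN2 quaternisation of the phosphine (phosphonium salt formation), the secondary bromide needing the high temperature; the stereocentre of the racemic salt disappears when that carbon becomes the ylide carbon C5'.

Step 5
Reactants: 7 butane-1,3-diylbis(triphenylphosphonium) dibromide; 5 2,2-dimethyl-3-oxo-5-(triisopropylsilyl)pent-4-ynal
Product: 9 triisopropyl[(2,6,6-trimethylcyclohexa-1,4-dien-1-yl)ethynyl]silane, via Z-alkenylphosphonium bromide 8 (not isolated)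
Conditions: KN(SiMe3)2 (1.0 equiv), THF, −78 °C; then 5, −78 → 0 °C; then KN(SiMe3)2 (1.1 equiv), 0 → 50 °C, high dilution
Reagents that add atoms: none
Why: One equivalent of base should remove the more acidic, less hindered CH2–P proton of 7, and this unstabilised primary ylide should olefinate the aldehyde of 5 (more reactive than the ynone carbonyl next to the quaternary carbon) through the kinetic cis-oxaphosphetane to the Z-alkene 8, which makes the C2'–C3' bond; the second equivalent then unmasks the secondary ylide at C5', whose intramolecular Wittig reaction with the C6' ketone makes C5'=C6' and closes ring B. The closest known reaction type is the bis-Wittig annulation of alkane-1,3-diylbis(phosphonium) salts with dicarbonyl compounds to cyclic dienes, together with the intramolecular Wittig closure of keto-phosphonium salts to tetrasubstituted cycloalkenes. Ring B closes by 6-exo-trig attack of the ylide carbon on the ketone, and only the Z-isomer of 8 can reach it, so the ring fixes the geometry of both double bonds. No stereocentre is formed here; the C3' centre is placed in step 6 on the C2'=C3' olefin that this step lays down. The step needs chemoselectivity (aldehyde before ketone, primary before secondary ylide) and 1,2- rather than 1,4-attack on the ynone: the quaternary C1' makes 5 non-enolisable, the two portions of base order the two olefinations, and conjugate attack would need an eight-membered ring.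

Step 6
Reactants: 9 triisopropyl[(2,6,6-trimethylcyclohexa-1,4-dien-1-yl)ethynyl]silane
Product: 11 (1R)-3,5,5-trimethyl-4-[(triisopropylsilyl)ethynyl]cyclohex-3-en-1-ol, via trialkylborane 10 (not isolated)
Conditions: (−)-Ipc2BH (diisopinocampheylborane from (+)-α-pinene, 1.3 equiv), THF, −25 → 0 °C; then 3 M NaOH, 30% H2O2, 0 °C → rt
Reagents that add atoms: hydrogen peroxide, OO
Why: Asymmetric hydroboration–oxidation of the cis-disubstituted C2'=C3' olefin: boron should go to C3', away from the quaternary C1', the reagent from (+)-α-pinene should select the face that gives the (3'R)-carbinol (the sense known for cis-olefins), oxidation proceeds with retention, and the tetrasubstituted enyne shielded by the ring methyls and the triisopropylsilyl group should react much more slowly.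

Step 7
Reactants: 12 but-2-yn-1-ol
Product: 13 (2E)-3-iodobut-2-en-1-ol
Conditions: Cp2Zr(H)Cl (2.2 equiv), THF, rt; then I2, 0 °C
Reagents that add atoms: iodine, II
Why: Syn-hydrozirconation of the internal alkyne with excess reagent should place zirconium on the carbon next to the small methyl group, and iodinolysis with retention gives the E-vinyl iodide; no stereocentre is formed.

Step 8
Reactants: 11 (1R)-3,5,5-trimethyl-4-[(triisopropylsilyl)ethynyl]cyclohex-3-en-1-ol; 13 (2E)-3-iodobut-2-en-1-ol
Product: 15 (1R)-4-[(3E)-5-hydroxy-3-methylpent-3-en-1-yn-1-yl]-3,5,5-trimethylcyclohex-3-en-1-ol, via terminal alkyne 14 (not isolated)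
Conditions: Bu4NF (1.2 equiv), Pd(PPh3)4 (5 mol %), CuI (10 mol %), THF, rt
Reagents that add atoms: none
Why: Fluoride cleaves the alkynyl C–Si bond and the freed alkyne enters a Sonogashira coupling with the vinyl iodide with retention of the E-geometry (9'E); the C3' stereocentre is not touched.

Step 9
Reactants: 15 (1R)-4-[(3E)-5-hydroxy-3-methylpent-3-en-1-yn-1-yl]-3,5,5-trimethylcyclohex-3-en-1-ol
Product: 16 (2E)-5-[(4R)-4-hydroxy-2,6,6-trimethylcyclohex-1-en-1-yl]-3-methylpent-2-en-4-ynal
Conditions: MnO2 (20 equiv), CH2Cl2, rt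
Reagents that add atoms: none
Why: Allylic oxidation with MnO2 should convert only the primary allylic alcohol into the enal, the saturated secondary carbinol at C3' being inert.

Step 10
Reactants: 16 (2E)-5-[(4R)-4-hydroxy-2,6,6-trimethylcyclohex-1-en-1-yl]-3-methylpent-2-en-4-ynal
Product: 17 (1R)-3,5,5-trimethyl-4-[(3E)-3-methyl-5-oxopent-3-en-1-yn-1-yl]cyclohex-3-en-1-yl benzoate
Conditions: BzCl (1.3 equiv), pyridine, DMAP (5 mol %), CH2Cl2, 0 °C → rt
Reagents that add atoms: benzoyl chloride, O=C(Cl)c1ccccc1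
Why: DMAP-catalysed O-acylation protects C3'–OH for the carbanion chemistry, with retention of configuration.

Step 11
Reactants: 18 2,6,6-trimethylcyclohex-2-ene-1,4-dione (ketoisophorone)
Product: 19 (4R)-4-hydroxy-2,6,6-trimethylcyclohex-2-en-1-one
Conditions: RuCl[(R,R)-TsDPEN](p-cymene) (0.5 mol %), iPrOH, rt
Reagents that add atoms: none
Why: Asymmetric transfer hydrogenation should reduce the less hindered C4 carbonyl of the ene-dione, the (R,R)-ligand giving the (R)-carbinol by the CH/π model in which the ring olefin takes the place of the aryl group.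

Step 12
Reactants: 19 (4R)-4-hydroxy-2,6,6-trimethylcyclohex-2-en-1-one; 20 (2E)-3-methylpent-2-en-4-yn-1-ol
Product: 21 (1R,4R)-1-[(3E)-5-hydroxy-3-methylpent-3-en-1-yn-1-yl]-2,6,6-trimethylcyclohex-2-ene-1,4-diol
Conditions: 20 (2.2 equiv), n-BuLi (4.4 equiv), THF, −78 → −20 °C; then 19, −78 → 0 °C; H2O
Reagents that add atoms: none
Why: 1,2-Addition of the lithium acetylide to the enone carbonyl: in the half-chair with the C4 oxygen pseudo-equatorial the nucleophile should enter axially, anti to the axial 6-methyl group and on the face of the lithium alkoxide that can guide it, so the side chain comes in cis to that oxygen and the tertiary carbinol (C6 of ring A) is set by 1,4-relay.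

Step 13
Reactants: 21 (1R,4R)-1-[(3E)-5-hydroxy-3-methylpent-3-en-1-yn-1-yl]-2,6,6-trimethylcyclohex-2-ene-1,4-diol
Product: 22 (1R,4R)-1-[(1E,3E)-5-hydroxy-3-methylpenta-1,3-dien-1-yl]-2,6,6-trimethylcyclohex-2-ene-1,4-diol
Conditions: NaAlH2(OCH2CH2OMe)2 (4 equiv), THF, 0 °C → rt; aq. KNaC4H4O6
Reagents that add atoms: none
Why: Alkoxide-directed trans-hydroalumination of the propargylic alcohol and protonolysis should give the 7E-olefin, leaving the ring olefin and the 9E-olefin untouched.

Step 14
Reactants: 22 (1R,4R)-1-[(1E,3E)-5-hydroxy-3-methylpenta-1,3-dien-1-yl]-2,6,6-trimethylcyclohex-2-ene-1,4-diol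
Product: 23 (2E,4E)-5-[(1R,4R)-1,4-dihydroxy-2,6,6-trimethylcyclohex-2-en-1-yl]-3-methylpenta-2,4-dienal
Conditions: TEMPO (10 mol %), PhI(OAc)2 (1.1 equiv), CH2Cl2, rt
Reagents that add atoms: none
Why: Oxoammonium (TEMPO) oxidation is selective for the primary allylic alcohol over the secondary and tertiary ones and should give the dienal without touching the stereocentres.

Step 15
Reactants: 23 (2E,4E)-5-[(1R,4R)-1,4-dihydroxy-2,6,6-trimethylcyclohex-2-en-1-yl]-3-methylpenta-2,4-dienal
Product: 24 (1S,4R)-4-hydroxy-3,5,5-trimethyl-4-[(1E,3E)-3-methyl-5-oxopenta-1,3-dien-1-yl]cyclohex-2-en-1-yl benzoate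
Conditions: PhCO2H (1.5 equiv), PPh3 (1.5 equiv), DIAD (1.5 equiv), THF, 0 °C → rt
Reagents that add atoms: benzoic acid, O=C(O)c1ccccc1
Why: Mitsunobu esterification should invert the secondary allylic carbinol (C3 of ring A) by SN2 displacement of the oxyphosphonium group, giving the (3S)-benzoate cis to the tertiary 6-OH, which is too hindered to react.

Step 16
Reactants: 25 (2E,4E,6E)-2,7-dimethylocta-2,4,6-trienedial
Product: 26 (2E,4E,6E)-2,7-dimethylocta-2,4,6-triene-1,8-diol
Conditions: NaBH4 (1.0 equiv), MeOH/THF, 0 °C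
Reagents that add atoms: none
Why: 1,2-Reduction of both enal carbonyls by borohydride keeps the all-E triene.

Step 17
Reactants: 26 (2E,4E,6E)-2,7-dimethylocta-2,4,6-triene-1,8-diol
Product: 27 (2E,4E,6E)-1,8-dibromo-2,7-dimethylocta-2,4,6-triene
Conditions: PBr3 (0.7 equiv), pyridine (cat.), Et2O, −10 °C
Reagents that add atoms: phosphorus tribromide, BrP(Br)Br
Why: Bromination of the primary allylic alcohols through their phosphite esters at low temperature should keep the E-geometry.

Step 18
Reactants: 27 (2E,4E,6E)-1,8-dibromo-2,7-dimethylocta-2,4,6-triene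
Product: 28 tetraethyl [(2E,4E,6E)-2,7-dimethylocta-2,4,6-triene-1,8-diyl]bis(phosphonate)
Conditions: P(OEt)3 (6 equiv, neat), 120 °C
Reagents that add atoms: triethyl phosphite, CCOP(OCC)OCC
Why: Michaelis–Arbuzov reaction of the allylic dibromide.

Step 19
Reactants: 28 tetraethyl [(2E,4E,6E)-2,7-dimethylocta-2,4,6-triene-1,8-diyl]bis(phosphonate); 17 ring B benzoate aldehyde
Product: 29 diethyl [(2E,4E,6E,8E,10E)-13-[(4R)-4-(benzoyloxy)-2,6,6-trimethylcyclohex-1-en-1-yl]-2,7,11-trimethyltrideca-2,4,6,8,10-pentaen-12-yn-1-yl]phosphonate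
Conditions: 28 (3.0 equiv), NaN(SiMe3)2 (1.1 equiv), THF, −78 °C; then 17, −78 → 0 °C, dark
Reagents that add atoms: none
Why: Horner–Wadsworth–Emmons olefination of the aldehyde by the mono-anion of the bis-phosphonate, used in excess to suppress double reaction, should form C11'=C12' with the E-preference of allylic phosphonates; the 9'E-olefin is never part of a carbanion.

Step 20
Reactants: 29 C25 phosphonate; 24 ring A benzoate aldehyde
Product: 30 all-E 3,3'-dibenzoate of the target
Conditions: NaN(SiMe3)2 (1.1 equiv), THF, −78 °C; then 24, −78 → 0 °C, dark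
Reagents that add atoms: none
Why: The second Horner–Wadsworth–Emmons olefination should form C11=C12 (E) and complete the C40 chain, the tertiary alcohol and the benzoates being inert at low temperature.

Step 21
Reactants: 30 all-E 3,3'-dibenzoate of the target
Product: 31 target triol (ring A 3S,6R; ring B 3'R; all-E)
Conditions: K2CO3 (0.5 equiv), MeOH/THF, rt, dark
Reagents that add atoms: none
Why: Base-catalysed transesterification removes both benzoates under conditions that spare the acid-sensitive tertiary allylic alcohol and the polyene; no stereocentre is affected.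

## Compound list

1 | methyl 3-hydroxy-2,2-dimethylpropanoate | COC(=O)C(C)(C)CO | starting material
2 | 3-hydroxy-N-methoxy-N,2,2-trimethylpropanamide | CON(C)C(=O)C(C)(C)CO | intermediate
3 | ethynyltriisopropylsilane | C#C[Si](C(C)C)(C(C)C)C(C)C | starting material
4 | 1-hydroxy-2,2-dimethyl-5-(triisopropylsilyl)pent-4-yn-3-one | CC(C)[Si](C(C)C)(C(C)C)C#CC(=O)C(C)(C)CO | intermediate
5 | 2,2-dimethyl-3-oxo-5-(triisopropylsilyl)pent-4-ynal | CC(C)[Si](C(C)C)(C(C)C)C#CC(=O)C(C)(C)C=O | intermediate
6 | 1,3-dibromobutane (racemic) | CC(Br)CCBr | starting material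
7 | butane-1,3-diylbis(triphenylphosphonium) dibromide (racemic) | CC(CC[P+](c1ccccc1)(c1ccccc1)c1ccccc1)[P+](c1ccccc1)(c1ccccc1)c1ccccc1.[Br-].[Br-] | intermediate
8 | [(4Z)-6,6-dimethyl-7-oxo-9-(triisopropylsilyl)non-4-en-8-yn-2-yl]triphenylphosphonium bromide (racemic, not isolated) | CC(C/C=C\C(C)(C)C(=O)C#C[Si](C(C)C)(C(C)C)C(C)C)[P+](c1ccccc1)(c1ccccc1)c1ccccc1.[Br-] | intermediate
9 | triisopropyl[(2,6,6-trimethylcyclohexa-1,4-dien-1-yl)ethynyl]silane | CC1=C(C#C[Si](C(C)C)(C(C)C)C(C)C)C(C)(C)C=CC1 | intermediate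
10 | bis(isopinocampheyl)[(1R)-3,5,5-trimethyl-4-[(triisopropylsilyl)ethynyl]cyclohex-3-en-1-yl]borane (not isolated) | CC(C)[Si](C(C)C)(C(C)C)C#CC1=C(C)C[C@@H](B([C@@H]2C[C@@H]3C[C@H]([C@H]2C)C3(C)C)[C@@H]2C[C@@H]3C[C@H]([C@H]2C)C3(C)C)CC1(C)C | intermediate
11 | (1R)-3,5,5-trimethyl-4-[(triisopropylsilyl)ethynyl]cyclohex-3-en-1-ol | CC(C)[Si](C(C)C)(C(C)C)C#CC1=C(C)C[C@@H](O)CC1(C)C | intermediate
12 | but-2-yn-1-ol | CC#CCO | starting material
13 | (2E)-3-iodobut-2-en-1-ol | C/C(I)=C\CO | intermediate
14 | (1R)-4-ethynyl-3,5,5-trimethylcyclohex-3-en-1-ol (not isolated) | C#CC1=C(C)C[C@@H](O)CC1(C)C | intermediate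
15 | (1R)-4-[(3E)-5-hydroxy-3-methylpent-3-en-1-yn-1-yl]-3,5,5-trimethylcyclohex-3-en-1-ol | OC/C=C(\C)C#CC1=C(C)C[C@@H](O)CC1(C)C | intermediate
16 | (2E)-5-[(4R)-4-hydroxy-2,6,6-trimethylcyclohex-1-en-1-yl]-3-methylpent-2-en-4-ynal | O=C/C=C(\C)C#CC1=C(C)C[C@@H](O)CC1(C)C | intermediate
17 | (1R)-3,5,5-trimethyl-4-[(3E)-3-methyl-5-oxopent-3-en-1-yn-1-yl]cyclohex-3-en-1-yl benzoate | O=C/C=C(\C)C#CC1=C(C)C[C@@H](OC(=O)c2ccccc2)CC1(C)C | intermediate
18 | 2,6,6-trimethylcyclohex-2-ene-1,4-dione | CC1=CC(=O)CC(C)(C)C1=O | starting material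
19 | (4R)-4-hydroxy-2,6,6-trimethylcyclohex-2-en-1-one | CC1=C[C@H](O)CC(C)(C)C1=O | intermediate
20 | (2E)-3-methylpent-2-en-4-yn-1-ol | C#C/C(C)=C/CO | starting material
21 | (1R,4R)-1-[(3E)-5-hydroxy-3-methylpent-3-en-1-yn-1-yl]-2,6,6-trimethylcyclohex-2-ene-1,4-diol | CC1=C[C@H](O)CC(C)(C)[C@]1(O)C#C/C(C)=C/CO | intermediate
22 | (1R,4R)-1-[(1E,3E)-5-hydroxy-3-methylpenta-1,3-dien-1-yl]-2,6,6-trimethylcyclohex-2-ene-1,4-diol | CC1=C[C@H](O)CC(C)(C)[C@]1(O)/C=C/C(C)=C/CO | intermediate
23 | (2E,4E)-5-[(1R,4R)-1,4-dihydroxy-2,6,6-trimethylcyclohex-2-en-1-yl]-3-methylpenta-2,4-dienal | CC1=C[C@H](O)CC(C)(C)[C@]1(O)/C=C/C(C)=C/C=O | intermediate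
24 | (1S,4R)-4-hydroxy-3,5,5-trimethyl-4-[(1E,3E)-3-methyl-5-oxopenta-1,3-dien-1-yl]cyclohex-2-en-1-yl benzoate | CC1=C[C@@H](OC(=O)c2ccccc2)CC(C)(C)[C@]1(O)/C=C/C(C)=C/C=O | intermediate
25 | (2E,4E,6E)-2,7-dimethylocta-2,4,6-trienedial | O=C/C(C)=C/C=C/C=C(C)/C=O | starting material
26 | (2E,4E,6E)-2,7-dimethylocta-2,4,6-triene-1,8-diol | OC/C(C)=C/C=C/C=C(C)/CO | intermediate
27 | (2E,4E,6E)-1,8-dibromo-2,7-dimethylocta-2,4,6-triene | BrC/C(C)=C/C=C/C=C(C)/CBr | intermediate
28 | tetraethyl [(2E,4E,6E)-2,7-dimethylocta-2,4,6-triene-1,8-diyl]bis(phosphonate) | CCOP(=O)(OCC)C/C(C)=C/C=C/C=C(C)/CP(=O)(OCC)OCC | intermediate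
29 | diethyl [(2E,4E,6E,8E,10E)-13-[(4R)-4-(benzoyloxy)-2,6,6-trimethylcyclohex-1-en-1-yl]-2,7,11-trimethyltrideca-2,4,6,8,10-pentaen-12-yn-1-yl]phosphonate | CCOP(=O)(OCC)C/C(C)=C/C=C/C=C(C)/C=C/C=C(\C)C#CC1=C(C)C[C@@H](OC(=O)c2ccccc2)CC1(C)C | intermediate
30 | all-E 3,3'-dibenzoate of the target (ring A 3S,6R; ring B 3'R) | CC1=C[C@@H](OC(=O)c2ccccc2)CC(C)(C)[C@]1(O)/C=C/C(C)=C/C=C/C(C)=C/C=C/C=C(C)/C=C/C=C(\C)C#CC1=C(C)C[C@@H](OC(=O)c2ccccc2)CC1(C)C | intermediate
31 | all-E triol: ring A (3S,6R)-3,6-dihydroxy-4-ene, ring B (3'R)-3'-hydroxy-7',8'-didehydro | CC1=C[C@@H](O)CC(C)(C)[C@]1(O)/C=C/C(C)=C/C=C/C(C)=C/C=C/C=C(C)/C=C/C=C(\C)C#CC1=C(C)C[C@@H](O)CC1(C)C | target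

## Step count and risks

Total steps: 21. Longest linear sequence: 11 steps (steps 1, 2, 3, 5, 6, 8, 9, 10, 19, 20, 21).

Steps most likely to fail:

1. Step 6 (asymmetric hydroboration). The hindered ring olefin next to the quaternary carbon may react so slowly that hydroboration of the silyl-capped enyne or loss of α-pinene from the reagent competes, eroding chemo-, regio- and enantioselectivity. Fallback, setting out from 9 and returning at 11: hydroboration with 9-BBN (which prefers olefins to internal alkynes) and alkaline peroxide oxidation would give racemic 3,5,5-trimethyl-4-[(triisopropylsilyl)ethynyl]cyclohex-3-en-1-ol F1. Lipase-catalysed transesterification (Burkholderia cepacia lipase, vinyl acetate) should, by the empirical size rule for lipases, acetylate the (R)-enantiomer to the (1R)-acetate F2 and leave the (1S)-alcohol F3, which is separated. Methanolysis of F2 (K2CO3, MeOH) would give 11.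

2. Step 5 (double Wittig annulation). The secondary ylide may pair with the aldehyde, the β-keto aldehyde may be cleaved by base, or the second, intramolecular olefination at the hindered ynone carbonyl may lose to oligomerisation. Fallback, setting out from 5 and returning at 9, making the same two bonds one at a time: Z-selective Wittig reaction of 5 with the ylide of (3-hydroxybutyl)triphenylphosphonium bromide F4 (prepared from 4-bromobutan-2-ol and PPh3; two equivalents of KN(SiMe3)2) would give (5Z)-8-hydroxy-4,4-dimethyl-1-(triisopropylsilyl)non-5-en-1-yn-3-one F5. An Appel-type iodination (I2, PPh3, imidazole) would give the secondary iodide (5Z)-8-iodo-4,4-dimethyl-1-(triisopropylsilyl)non-5-en-1-yn-3-one F6. A Barbier cyclisation with SmI2 in THF/HMPA would close ring B at C5'–C6' to 2,6,6-trimethyl-1-[(triisopropylsilyl)ethynyl]cyclohex-4-en-1-ol F7 as a diastereomer mixture. Dehydration of this tertiary propargylic alcohol (POCl3, pyridine), for which only H-5' is available, would give 9.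

3. Step 12 (acetylide addition). The facial selectivity may be lower than, or opposite to, the 1,4-relay model; a low selectivity would be handled by separating the C6 epimers at the triol stage and using the series that fits the major one. Fallback for the opposite sense, setting out from 18 and returning at 24 without the inversion: transfer hydrogenation of 18 with RuCl[(S,S)-TsDPEN](p-cymene) would give (4S)-4-hydroxy-2,6,6-trimethylcyclohex-2-en-1-one F8. Addition of the dianion of 20 anti to the oxygen would give (1R,4S)-1-[(3E)-5-hydroxy-3-methylpent-3-en-1-yn-1-yl]-2,6,6-trimethylcyclohex-2-ene-1,4-diol F9, which already has the 3,6-cis-diol. Hydroalumination as in step 13 would give (1R,4S)-1-[(1E,3E)-5-hydroxy-3-methylpenta-1,3-dien-1-yl]-2,6,6-trimethylcyclohex-2-ene-1,4-diol F10. Oxidation as in step 14 would give (2E,4E)-5-[(1R,4S)-1,4-dihydroxy-2,6,6-trimethylcyclohex-2-en-1-yl]-3-methylpenta-2,4-dienal F11. Benzoylation with retention (BzCl, pyridine, DMAP) would give 24.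

Further compounds
F1 | step 6 | racemic 3,5,5-trimethyl-4-[(triisopropylsilyl)ethynyl]cyclohex-3-en-1-ol | CC(C)[Si](C(C)C)(C(C)C)C#CC1=C(C)CC(O)CC1(C)C
F2 | step 6 | (1R)-3,5,5-trimethyl-4-[(triisopropylsilyl)ethynyl]cyclohex-3-en-1-yl acetate | CC(C)[Si](C(C)C)(C(C)C)C#CC1=C(C)C[C@@H](OC(C)=O)CC1(C)C
F3 | step 6 | (1S)-3,5,5-trimethyl-4-[(triisopropylsilyl)ethynyl]cyclohex-3-en-1-ol | CC(C)[Si](C(C)C)(C(C)C)C#CC1=C(C)C[C@H](O)CC1(C)C
F4 | step 5 | (3-hydroxybutyl)triphenylphosphonium bromide (racemic) | CC(O)CC[P+](c1ccccc1)(c1ccccc1)c1ccccc1.[Br-]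
F5 | step 5 | (5Z)-8-hydroxy-4,4-dimethyl-1-(triisopropylsilyl)non-5-en-1-yn-3-one (racemic) | CC(O)C/C=C\C(C)(C)C(=O)C#C[Si](C(C)C)(C(C)C)C(C)C
F6 | step 5 | (5Z)-8-iodo-4,4-dimethyl-1-(triisopropylsilyl)non-5-en-1-yn-3-one (racemic) | CC(I)C/C=C\C(C)(C)C(=O)C#C[Si](C(C)C)(C(C)C)C(C)C
F7 | step 5 | 2,6,6-trimethyl-1-[(triisopropylsilyl)ethynyl]cyclohex-4-en-1-ol (diastereomer mixture) | CC1CC=CC(C)(C)C1(O)C#C[Si](C(C)C)(C(C)C)C(C)C
F8 | step 12 | (4S)-4-hydroxy-2,6,6-trimethylcyclohex-2-en-1-one | CC1=C[C@@H](O)CC(C)(C)C1=O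
F9 | step 12 | (1R,4S)-1-[(3E)-5-hydroxy-3-methylpent-3-en-1-yn-1-yl]-2,6,6-trimethylcyclohex-2-ene-1,4-diol | CC1=C[C@@H](O)CC(C)(C)[C@]1(O)C#C/C(C)=C/CO
F10 | step 12 | (1R,4S)-1-[(1E,3E)-5-hydroxy-3-methylpenta-1,3-dien-1-yl]-2,6,6-trimethylcyclohex-2-ene-1,4-diol | CC1=C[C@@H](O)CC(C)(C)[C@]1(O)/C=C/C(C)=C/CO
F11 | step 12 | (2E,4E)-5-[(1R,4S)-1,4-dihydroxy-2,6,6-trimethylcyclohex-2-en-1-yl]-3-methylpenta-2,4-dienal | CC1=C[C@@H](O)CC(C)(C)[C@]1(O)/C=C/C(C)=C/C=O
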